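I was asked for 3 numbers: the first product at the end of delta, epsilon and alpha.

| setting | teal | violet | delta | epsilon | alpha |
|---|---|---|---|---|---|
| substrate | 18 mM | 18 mM | 18 mM | 18 mM | 18 mM |
| partner | 13 mM | 22 mM | 18.0 mM | 21.6 mM | 27.0 mM |
| capture agent | 0.90 mM | 0.90 mM | 0.900 mM | 0.900 mM | 0.900 mM |
| remark | run made earlier | run made earlier |  |  |  |
| time |  |  | 12 d | 12 d | 12 d |

| run | time / d | first product / % | bis adduct / % |
|---|---|---|---|
| teal | 0.500 | 38 | 1 |
| teal | 0.833 | 43 | 0 |
| teal | 1.67 | 51 | 0 |
| teal | 3.00 | 57 | 1 |
| teal | 6.00 | 61 | 3 |
| violet | 0.500 | 54 | 0 |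
| violet | 1.67 | 77 | 3 |
| violet | 3.00 | 78 | 5 |
| violet | 4.00 | 75 | 10 |
| violet | 6.00 | 76 | 6 |

(scatter of a reading: 1.5 percentage points)

- final first product, as a percentage of the substrate charged, for each flask in turn (delta, epsilon, alpha)



I reckoned in fractions of the substrate charge and built a ladder of rates from the violet run. On the top rung stands the first addition. Its integrated second-order law at 0.500 d gave

a = 1.74 d⁻¹, a clock of 0.574 d.

Lower down, teal at 6.00 d leaves 0.0522 of the substrate charge in partner unaccounted for, close to the capture charge of 0.0500. So I took the capture agent to hold a small slice of first product, though the readings do not time it.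

On the bottom rung stands the second addition. The last 3 violet readings average 7.00 % bis adduct at 4.33 d, beside 76.3 % first product and about 0.319 of free partner, so

s = 0.0664 d⁻¹, a clock of 15.1 d.

This is a rough reading, but the first addition is clearly faster than the second. Both steps take partner, so partner cancels from their competition. Leaving capture aside, first product rises while substrate divided by first product exceeds the crossover ratio, the inverse of the selectivity factor:

0.0381

I expected delta to end on the rising side and alpha far on the falling side.

The forecast gave 72 %, 74 % and 70 %, judging that “first product peaks near the middle flask and falls at high partner”.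

The flasks gave 76.0 %, 74.9 % and 59.6 %.

    bis adduct → over-reaction product (k = 2.10 × 10⁻⁴ h⁻¹)
    partner + first product → bis adduct + by-product (k = 0.350 M⁻¹ h⁻¹)
    bis adduct ⇌ isomer of the product (K = 0.760, k = 0.360 h⁻¹)
    first product + capture agent → trapped intermediate (k = 11.0 M⁻¹ h⁻¹)
    substrate + partner → first product + by-product (k = 4.80 M⁻¹ h⁻¹)
    partner + bis adduct → triple product + by-product (k = 0.260 M⁻¹ h⁻¹)

At 12.0 d, delta's ratio stood at 0.129, above the crossover 0.0381, and its first product had gone from 75.2 % at 6.00 d to 76.0 %. Alpha's ratio stood at 0.00102, below the crossover, and its first product had dropped from 68.6 % to 59.6 %. Part of why epsilon kept 74.9 % first product was the wearing away of capture agent, to 0 % of its charge, together with the falling level of partner: epsilon ends at 6.35 % with the first taken away and at 11.6 % with the second.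

The numbers in the tables come from a simulation for an exercise; noise was put on by code.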